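## Analysis of the target

The target (24) is a daucane sesquiterpenoid diester: a cyclopentane trans-fused to a cycloheptane through the quaternary, methyl-bearing C1 and the methine C5. Daucane locants are used throughout: C1 (fusion carbon, methyl), C2 (acetate), C3, C4 (isopropyl carbinol), C5, C6 (4-methoxybenzoate), C7, C8–C9 (epoxide, methyl on C8), C10 (free carbinol); β is the face that carries the C1 methyl. There are eight stereocentres (C1, C2, C4, C5, C6, C8, C9, C10). On the β face lie the C1 methyl, the C2 acetate, the C4 hydroxyl (isopropyl α) and the C10 hydroxyl; on the α face lie H-5, the C6 ester and the epoxide oxygen. The fragile groups are the trisubstituted epoxide next to a free secondary alcohol (migration with base, opening with acid), two different esters, and a tertiary alcohol β to C6, which dehydrates or undergoes retro-aldol cleavage at the ketone stage. The synthesis is hard because C1 is quaternary and flanked by three stereocentres (C2, C5, C10), and because three secondary oxygens (C2, C6, C10) must be told apart. The strategy rests on one feature: the cycloheptane divides into a four-carbon 2-oxygenated diene C7=C6(O)–C5=C1, whose inner double bond is the C=C of a cyclopentenone (ring C1–C5, carbonyl at C4, oxygen at C2), and a three-carbon unit C8–C9–C10 whose C8 substituent can enter as an ester. After that union every remaining substituent has its own handle: the C4 ketone, the C5=C6 enol ether and the C8 ester.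

## Retrosynthetic reasoning

**24 ⇒ 23.** The C8–C9 epoxide is removed first because it is the most fragile group. It goes back to the C8=C9 alkene of allylic alcohol 23. The forward step must deliver oxygen to the α face, anti to the equatorial 10β-hydroxyl; the axial C1 methyl over the β face should enforce this.

**23 ⇒ 22 ⇒ 20.** The 10β-hydroxyl is traced to enone 22, and the enone to the C9=C10 alkene of 20 by an ene reaction with singlet oxygen (through hydroperoxide 21). Only C8 carries an allylic hydrogen, since C1 is quaternary, so the structure fixes the regiochemistry. Passing through the ketone makes the configurations at C8 and C10 of 21 irrelevant and lets hydride, entering anti to the C1 methyl, set 10β. The C2 acetate is attached in the same flask, before a second free secondary hydroxyl exists.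

**20 ⇒ 19 ⇒ 18.** The anisoate is put on the only free secondary hydroxyl of 18 (C6), while C2 is still silylated and C4 is tertiary. This order is what distinguishes the three secondary oxygens: C2 by its silyl ether from the start, C6 by being alone when acylated, C10 by arriving last.

**18 ⇒ 17 ⇒ 16 ⇒ 15 ⇒ 13.** The C8 methyl is cut back to the ester that the carbenoid has to carry, and the C9=C10 alkene to the conjugated C8=C9 ester of 13 through deconjugative protonation of dienolate 14. The hydride steps sit here because no acyl group is yet present.

**13 ⇒ 12 ⇒ 11 ⇒ 10.** The C6 hydroxyl comes from ketone 12 by hydride delivered from the C4 hydroxyl (anti-1,3-diol). The ketone and H-5 come from the enol ether of 11, and the isopropyl carbinol from the C4 ketone of 10. Three contiguous centres are thus read off one vinylogous ester: nucleophile anti to the β substituents, protonation at C5, internal hydride at C6.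

**10 ⇒ 6 + 8 (key cut).** Bonds C7–C8 and C1–C10 are cut. This removes the seven-membered ring and the quaternary centre together and leaves two small fragments, diene 6 and vinyldiazoacetate 8. The cut is made here because only one stereocentre (C2) must be carried into the step and the product keeps three differentiated handles. Forward, the carbenoid cyclopropanates C6=C7 to give 9, and a [3,3] shift forms C1–C10.

**6 ⇒ 4 + 5; 4 ⇒ 3 ⇒ 2 ⇒ 1; 8 ⇒ 7.** The ethoxyvinyl group is attached by cross-coupling of iodoenone 4 with stannane 5. The methyl enone 3 comes from commercial, enantiopure silyloxy enone 1 by conjugate methylation (via 2) and re-oxidation, which avoids a resolution. Diazo transfer to 7 gives 8.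

## Alternatives that were turned down

**Alternative 1:** Buchner ring expansion. It cuts C1–C5 and C1–C10 and takes the seven-membered ring from a benzene ring. A copper carbene (for example with Cu(acac)2) from diazoketone A1 adds across the unsubstituted ipso–ortho bond of its 2-methoxy-4-methylphenyl group, and the norcaradiene opens to the cycloheptatriene A2.
- For: both rings and C1 arise in one step from a cheap arene, and the C8 methyl and the C4 carbinol come with the starting material. On brevity to the bicycle it is stronger than the chosen route, which needs four steps to turn an ester into that methyl.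
- Against: the carbene carbon bears a methyl group, so 1,2-hydride shift to an enone competes. The two ipso–ortho bonds differ, and addition at the methoxy-bearing one would mislead. A2 is a conjugated triene (C5=C6, C7=C8, C9=C10) prone to hydrogen shifts, and its three similar double bonds must be turned regio- and stereoselectively into H-5α, C6–Oα, the epoxide and C10–OHβ. C1 is controlled only by the C4 tertiary silyl ether, which itself needs an enantioselective synthesis.
- In its place the chosen route offers three electronically distinct handles and catalyst control of absolute configuration.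

**Alternative 2:** Carbene C–H insertion. It cuts C3–C4. Rh2(OAc)4 (divalent rhodium) converts diazoketone A3 into a carbenoid at C3 that inserts into the tertiary, oxygen-activated C4–H of the side chain on C5 and closes the cyclopentanone A4 with retention.
- For: 1,5-insertion into such a C–H bond is among the most dependable ring closures. The C4/C5 relationship and the trans fusion are fixed beforehand, so the β-hydroxy ketone hazard of the chosen route does not arise. The key step is probably more predictable than a sigmatropic shift at a fully substituted terminus.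
- Against: the whole difficulty moves into A3, a cycloheptenone that already carries C1, C5 and the carbinol centre, for which no ring-forming step is offered. A4 has no oxygen at C10, a methylene next to the quaternary carbon with no activating group in reach, and its two ketones (C2, C6) must be differentiated. Insertion at the isopropyl methine is a competing path.
- The chosen route is convergent, forms ring and quaternary centre together, and its ester leads by design to C10 oxygenation.

**Alternative 3:** Radical 1,6-addition. It cuts C1–C10. Cp2TiCl (trivalent titanium) opens the C1–C2 epoxide of A5 to the tertiary C1 radical, which adds to C10, the alkoxy-bearing end of the dienone, and protonation at C7 gives A6.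
- For: after the key step the C10 oxygen, the C8 methyl, the C8=C9 alkene and the C2 hydroxyl are all in place. Its end-game is clearly shorter than that of the chosen route.
- Against: seven-membered radical closure is slow beside capture of the tertiary radical by a second equivalent of the titanium reagent. The acceptor carbon carries a donor, so the nucleophilic radical is poorly matched. The dienolate formed can expel the C10 alkoxide. Two stereocentres (C1, C10) form without an evident bias, and A5 itself is a long, sensitive target.
- The chosen route offers a ring-forming step of an established type for seven-membered rings and quaternary carbons, a precursor four steps from a commercial enone, and catalyst-controlled configuration at C1.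

Key step: step 6

**Assumptions (remarks on the chemistry).**
- The dirhodium prolinate catalyst is assumed to show the same sense of induction as in its cyclopropanations of styrene with aryl- and vinyldiazoacetates. On the end-on model this makes Rh2(S-DOSP)4, tetrakis[(S)-N-(4-dodecylbenzenesulfonyl)prolinato]dirhodium, the matched catalyst for the (R)-silyl ether.
- C8 in 15–20 is an uncontrolled mixture of epimers that converges in step 16.

## Route

**Step 1**
Reactants: 1 (R)-4-(tert-butyldimethylsilyloxy)cyclopent-2-en-1-one
Product: 2 (3R,4R)-4-(tert-butyldimethylsilyloxy)-3-methyl-1-(trimethylsilyloxy)cyclopent-1-ene (methyl trans to OTBS)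
Conditions: Me2CuLi, TMSCl, THF, −78 °C; Et3N, cold NaHCO3 work-up
Reagents that add atoms: lithium dimethylcuprate [Li+].C[Cu-]C; chlorotrimethylsilane C[Si](C)(C)Cl
Why: Cuprate conjugate addition to the enone occurs anti to the C4 silyloxy group and the enolate is O-silylated at once, which fixes the C1=C2 enol regiochemistry and prevents enolate equilibration with loss of the β-silyloxy group; the new C3 stereocentre is destroyed in step 2.

**Step 2**
Reactants: 2 (3R,4R)-4-(tert-butyldimethylsilyloxy)-3-methyl-1-(trimethylsilyloxy)cyclopent-1-ene
Product: 3 (R)-4-(tert-butyldimethylsilyloxy)-3-methylcyclopent-2-en-1-one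
Conditions: Pd(OAc)2 (10 mol%), O2 (1 atm), DMSO, 25 °C
Reagents that add atoms: none
Why: Saegusa–Ito oxidation: the palladium enolate formed from the silyl enol ether undergoes β-hydride elimination of its only β-hydrogen (C3–H) and oxygen reoxidises the catalyst; the C4 stereocentre is not involved.

**Step 3**
Reactants: 3 (R)-4-(tert-butyldimethylsilyloxy)-3-methylcyclopent-2-en-1-one
Product: 4 (R)-4-(tert-butyldimethylsilyloxy)-2-iodo-3-methylcyclopent-2-en-1-one
Conditions: I2, pyridine, CH2Cl2, 0 → 25 °C
Reagents that add atoms: iodine II
Why: α-Iodination of an enone by the addition–elimination sequence with pyridine (conjugate addition, iodination of the enolate, loss of pyridinium); the β-methyl group slows the reaction but the silyl ether tolerates the weakly basic medium.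

**Step 4**
Reactants: 4 (R)-4-(tert-butyldimethylsilyloxy)-2-iodo-3-methylcyclopent-2-en-1-one; 5 tributyl(1-ethoxyvinyl)stannane
Product: 6 (R)-4-(tert-butyldimethylsilyloxy)-2-(1-ethoxyvinyl)-3-methylcyclopent-2-en-1-one
Conditions: Pd2(dba)3 (2.5 mol%), AsPh3, CuI, N-methylpyrrolidone, 40 °C; KF work-up, Et3N-treated silica
Reagents that add atoms: none
Why: Stille coupling of a 2-iodoenone with an α-alkoxyvinylstannane; copper iodide speeds transmetalation of the hindered stannane and the soft arsine ligand allows a mild temperature, so the acid-labile enol ether and the β-silyloxy ketone survive.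

**Step 5**
Reactants: 7 methyl but-3-enoate
Product: 8 methyl 2-diazobut-3-enoate
Conditions: 4-acetamidobenzenesulfonyl azide, DBU, MeCN, 0 °C; cold pentane extraction, used at once
Reagents that add atoms: 4-acetamidobenzenesulfonyl azide CC(=O)Nc1ccc(cc1)S(=O)(=O)N=[N+]=[N-]
Why: Regitz diazo transfer to the doubly activated methylene (allylic and α to the ester) with a sulfonyl azide and an amidine base; the product is kept cold and used immediately because it cyclises to a pyrazole on standing.

**Step 6**
Reactants: 6 (R)-4-(tert-butyldimethylsilyloxy)-2-(1-ethoxyvinyl)-3-methylcyclopent-2-en-1-one; 8 methyl 2-diazobut-3-enoate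
Product: 10 dienone ester (1β-methyl; 2β-OTBS; 4-oxo; 6-ethoxy-5-ene; 8-ene-8-CO2Me), via divinylcyclopropane 9 (not isolated)
Conditions: 8 (3 equiv, slow addition), Rh2(S-DOSP)4 (2 mol%), PhCF3, −20 → 25 °C; then toluene, 90 °C
Reagents that add atoms: none
Why: The dirhodium catalyst (divalent rhodium) turns 8 into an electrophilic donor–acceptor vinylcarbenoid, which adds to the electron-rich, unhindered CH2=C(OEt) bond (C6=C7) of 6 and leaves alone the tetrasubstituted, carbonyl-deactivated C1=C5 bond, the ketone and the C2–H. The closest known reaction type is the tandem cyclopropanation–Cope rearrangement (formal [4+3] cycloaddition) of vinyldiazoacetates with 2-oxygenated and ring-bearing dienes, including cases that create a quaternary carbon at the diene terminus. The three-membered ring closes by concerted, asynchronous carbene transfer (C7–C8 first, charge at C6 stabilised by OEt), and the usual end-on approach places the conjugating cyclopentenyl group cis to the vinyl group and OEt cis to the ester, which is the cis-divinylcyclopropane 9. The seven-membered ring closes by a [3,3]-sigmatropic shift through the boat transition state, in which C1–C10 forms between the two vinyl termini while the C6–C8 cyclopropane bond breaks, so the closure is a strain-driven pericyclic ring expansion. Because the C1 methyl must point inward in the boat the shift should need warming, but it is helped by polarisation, C10 being the end of an ester-stabilised allyl unit and C1 the β-carbon of the enone. The one new stereocentre, C1, follows from the cyclopropane configuration, since in the boat the cyclopentenone can offer only one face to C10; the chiral catalyst sets that configuration and its enantiomer is chosen so that this face is anti to the C2 silyloxy group (matched pair), which leaves the C1 methyl cis to the C2 oxygen. The step needs chemoselectivity (enol ether over enone alkene), cis selectivity in the cyclopropanation and face selectivity at C1, and these are secured by the electronic contrast of the two alkenes, by the donor group of the carbenoid and by the catalyst–C2 pairing.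

**Step 7**
Reactants: 10 dienone ester
Product: 11 tertiary alcohol (4β-OH; 4α-isopropyl; 6-ethoxy-5-ene; 8-ene-8-CO2Me; 2β-OTBS)
Conditions: i-PrMgCl, CeCl3 (anhydrous), THF, −78 °C; NaHCO3 work-up
Reagents that add atoms: isopropylmagnesium chloride CC(C)[Mg]Cl
Why: Organocerium reagents add 1,2 to hindered, enolisable ketones with little enolisation or hydride transfer and attack the vinylogous ester carbonyl much faster than the conjugated methyl ester at −78 °C; approach to C4 from the α face, anti to the C1 methyl and the C2 silyloxy group, should give the 4β-hydroxyl.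

**Step 8**
Reactants: 11 tertiary alcohol
Product: 12 β-hydroxy ketone (4β-OH; 5α-H; 6-oxo; 8-ene-8-CO2Me; 2β-OTBS)
Conditions: AcOH/NaOAc buffer (pH about 4.5), THF–H2O, 0 → 25 °C
Reagents that add atoms: water O
Why: Enol ether hydrolysis is general-acid catalysed (rate-limiting proton transfer to C5) whereas loss of the tertiary allylic hydroxyl needs specific acid, so a carboxylic acid buffer should favour the ketone over the dehydrative enone transposition; protonation of C5 anti to the C1 methyl, or equilibration through the enol, should give the trans-fused ketone, in which the isopropyl group is trans to C6 and the C4 hydroxyl hydrogen-bonds to the carbonyl.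

**Step 9**
Reactants: 12 β-hydroxy ketone
Product: 13 4β,6α-diol (8-ene-8-CO2Me; 2β-OTBS)
Conditions: Me4NBH(OAc)3, MeCN–AcOH, −30 °C
Reagents that add atoms: none
Why: Evans–Saksena reduction: the C4 hydroxyl exchanges an acetate on boron and delivers hydride internally to the β face of the C6 carbonyl, giving the anti-1,3-diol (6α-OH) against the steric bias of the axial C1 methyl; the conjugated ester and the silyl ether are not touched.

**Step 10**
Reactants: 13 4β,6α-diol
Product: 15 deconjugated ester (9-ene; CO2Me on sp3 C8; both C8 epimers), via lithium dienolate 14 (not isolated)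
Conditions: LiN(iPr)2 (4.5 equiv), THF–HMPA, −78 → −40 °C; then AcOH, THF, −78 °C
Reagents that add atoms: none
Why: Once both hydroxyls are lithium alkoxides the C10 hydrogens are the only acidic C–H, so γ-deprotonation gives the extended ester enolate, and kinetic protonation of such dienolates occurs at the α-carbon (C8), leaving the alkene at C9=C10 (deconjugative protonation); the C8 configuration need not be controlled because C8 returns to sp2 in step 16.

**Step 11**
Reactants: 15 deconjugated ester
Product: 16 triol (8-CH2OH; 9-ene; 4β-OH; 6α-OH; 2β-OTBS)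
Conditions: LiAlH4, THF, 0 °C
Reagents that add atoms: none
Why: Hydride reduction of the non-conjugated ester to the primary alcohol; the alkoxides of the two hydroxyls are inert and the silyl ether survives at 0 °C.

**Step 12**
Reactants: 16 triol
Product: 17 primary 4-toluenesulfonate of 16
Conditions: TsCl (1.1 equiv), pyridine, CH2Cl2, 0 °C
Reagents that add atoms: 4-toluenesulfonyl chloride Cc1ccc(cc1)S(Cl)(=O)=O
Why: Sulfonylation is selective for the primary hydroxyl over the hindered secondary C6 hydroxyl and the tertiary C4 hydroxyl.

**Step 13**
Reactants: 17 primary 4-toluenesulfonate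
Product: 18 8-methyl-9-ene diol (4β-OH; 6α-OH; 2β-OTBS)
Conditions: LiEt3BH (5 equiv), THF, 0 → 25 °C
Reagents that add atoms: none
Why: SN2 displacement of a primary sulfonate by the strong hydride donor LiEt3BH gives the methyl group; excess reagent is used because the two hydroxyls consume hydride, and direct displacement is expected to outrun internal etherification by the C6 alkoxide.

**Step 14**
Reactants: 18 8-methyl-9-ene diol
Product: 19 6α-(4-methoxybenzoate) of 18
Conditions: 4-methoxybenzoyl chloride, DMAP, pyridine, CH2Cl2, 25 °C
Reagents that add atoms: 4-methoxybenzoyl chloride COc1ccc(cc1)C(Cl)=O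
Why: DMAP-catalysed acylation of the only free secondary hydroxyl; the tertiary C4 hydroxyl does not react under these conditions.

**Step 15**
Reactants: 19 6α-(4-methoxybenzoate)
Product: 20 2β-alcohol (4β-OH; 6α-anisoate; 8-methyl; 9-ene)
Conditions: HF·pyridine, THF–pyridine, 0 → 25 °C
Reagents that add atoms: none
Why: Fluoride cleaves the silyl ether; the buffered reagent is neither basic enough to cause acyl migration nor acidic enough to dehydrate the tertiary alcohol.

**Step 16**
Reactants: 20 2β-alcohol
Product: 22 enone (8-en-10-one; 2β-OAc; 4β-OH; 6α-anisoate), via allylic hydroperoxide 21 (not isolated)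
Conditions: O2, tetraphenylporphyrin (cat.), visible light, CH2Cl2, 0 °C; then Ac2O, pyridine, DMAP, 0 → 25 °C
Reagents that add atoms: oxygen O=O; acetic anhydride CC(=O)OC(C)=O
Why: Schenck ene reaction: singlet oxygen bonds to C10 while the C8 hydrogen is transferred and the double bond moves to C8=C9, and since only C8 offers an allylic hydrogen a single regioisomer can form. Acetic anhydride then acylates the hydroperoxide, whose peracetate loses acetic acid to give the ketone (Kornblum–DeLaMare-type dehydration), erasing the uncontrolled C8 and C10 configurations, and it acetylates the free C2 hydroxyl but not the tertiary one.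

**Step 17**
Reactants: 22 enone
Product: 23 10β-allylic alcohol (8-ene; 2β-OAc; 4β-OH; 6α-anisoate)
Conditions: NaBH4, CeCl3·7H2O, MeOH, −40 → 0 °C
Reagents that add atoms: none
Why: Luche reduction gives 1,2-reduction of the enone; hydride should enter C10 from the α face, anti to the axial methyl on the neighbouring quaternary C1, which places the hydroxyl β (equatorial), and both esters survive at low temperature.

**Step 18**
Reactants: 23 10β-allylic alcohol
Product: 24 the target, 2β-acetoxy-8α,9α-epoxy-4β,10β-dihydroxy-6α-(4-methoxybenzoyloxy)-5α-daucane
Conditions: dimethyldioxirane, acetone, 0 °C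
Reagents that add atoms: dimethyldioxirane CC1(C)OO1
Why: Epoxidation of the electron-rich trisubstituted alkene by a neutral dioxirane; in the chair-like cycloheptene the axial C1 methyl lies over the β face of C8=C9 while the α face carries only hydrogens (10β-OH and the 6α-ester are equatorial), and acetone suppresses hydroxyl-directed delivery, so the α-epoxide is expected; the neutral medium avoids epoxide migration or opening.

## Compound list

1 | (R)-4-(tert-butyldimethylsilyloxy)cyclopent-2-en-1-one | O=C1C=C[C@H](O[Si](C)(C)C(C)(C)C)C1 | starting material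
2 | (3R,4R)-4-(tert-butyldimethylsilyloxy)-3-methyl-1-(trimethylsilyloxy)cyclopent-1-ene | C[C@@H]1C=C(O[Si](C)(C)C)C[C@H]1O[Si](C)(C)C(C)(C)C | intermediate
3 | (R)-4-(tert-butyldimethylsilyloxy)-3-methylcyclopent-2-en-1-one | CC1=CC(=O)C[C@H]1O[Si](C)(C)C(C)(C)C | intermediate
4 | (R)-4-(tert-butyldimethylsilyloxy)-2-iodo-3-methylcyclopent-2-en-1-one | CC1=C(I)C(=O)C[C@H]1O[Si](C)(C)C(C)(C)C | intermediate
5 | tributyl(1-ethoxyvinyl)stannane | CCCC[Sn](CCCC)(CCCC)C(=C)OCC | starting material
6 | (R)-4-(tert-butyldimethylsilyloxy)-2-(1-ethoxyvinyl)-3-methylcyclopent-2-en-1-one | C=C(OCC)C1=C(C)[C@H](O[Si](C)(C)C(C)(C)C)CC1=O | intermediate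
7 | methyl but-3-enoate | C=CCC(=O)OC | starting material
8 | methyl 2-diazobut-3-enoate | C=CC(=[N+]=[N-])C(=O)OC | intermediate
9 | methyl (1S,2R)-2-ethoxy-1-ethenyl-2-[(3R)-3-(tert-butyldimethylsilyloxy)-2-methyl-5-oxocyclopent-1-en-1-yl]cyclopropane-1-carboxylate (vinyl and cyclopentenyl cis) | COC(=O)[C@]1(C=C)C[C@@]1(OCC)C2=C(C)[C@H](O[Si](C)(C)C(C)(C)C)CC2=O | intermediate (not isolated)
10 | dienone ester: 1β-methyl, 2β-OTBS, C4 ketone, C5=C6 ethyl enol ether, C8=C9 with CO2Me on C8 | COC(=O)C1=CC[C@@]2(C)[C@H](O[Si](C)(C)C(C)(C)C)CC(=O)C2=C(OCC)C1 | intermediate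
11 | tertiary alcohol: 4β-OH, 4α-isopropyl, C5=C6 ethyl enol ether, C8=C9 ester, 2β-OTBS | COC(=O)C1=CC[C@@]2(C)[C@H](O[Si](C)(C)C(C)(C)C)C[C@@](O)(C(C)C)C2=C(OCC)C1 | intermediate
12 | β-hydroxy ketone: 4β-OH, 5α-H (trans fusion), C6 ketone, C8=C9 ester, 2β-OTBS | COC(=O)C1=CC[C@@]2(C)[C@H](O[Si](C)(C)C(C)(C)C)C[C@@](O)(C(C)C)[C@@H]2C(=O)C1 | intermediate
13 | 4β,6α-diol with C8=C9 ester and 2β-OTBS | COC(=O)C1=CC[C@@]2(C)[C@H](O[Si](C)(C)C(C)(C)C)C[C@@](O)(C(C)C)[C@@H]2[C@@H](O)C1 | intermediate
14 | trilithium salt: ester dienolate (C8=C(OMe)O−, C9=C10) with C4 and C6 alkoxides | COC([O-])=C1C=C[C@@]2(C)[C@H](O[Si](C)(C)C(C)(C)C)C[C@@]([O-])(C(C)C)[C@@H]2[C@@H]([O-])C1.[Li+].[Li+].[Li+] | intermediate (not isolated)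
15 | deconjugated ester: C9=C10, CO2Me on sp3 C8 (both epimers), 4β,6α-diol, 2β-OTBS | COC(=O)C1C=C[C@@]2(C)[C@H](O[Si](C)(C)C(C)(C)C)C[C@@](O)(C(C)C)[C@@H]2[C@@H](O)C1 | intermediate
16 | triol: C8–CH2OH, C9=C10, 4β-OH, 6α-OH, 2β-OTBS | OCC1C=C[C@@]2(C)[C@H](O[Si](C)(C)C(C)(C)C)C[C@@](O)(C(C)C)[C@@H]2[C@@H](O)C1 | intermediate
17 | primary 4-toluenesulfonate of 16 | Cc1ccc(cc1)S(=O)(=O)OCC3C=C[C@@]2(C)[C@H](O[Si](C)(C)C(C)(C)C)C[C@@](O)(C(C)C)[C@@H]2[C@@H](O)C3 | intermediate
18 | 8-methyl-9-ene diol: 4β-OH, 6α-OH, 2β-OTBS | CC1C=C[C@@]2(C)[C@H](O[Si](C)(C)C(C)(C)C)C[C@@](O)(C(C)C)[C@@H]2[C@@H](O)C1 | intermediate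
19 | 6α-(4-methoxybenzoate) of 18 | CC1C=C[C@@]2(C)[C@H](O[Si](C)(C)C(C)(C)C)C[C@@](O)(C(C)C)[C@@H]2[C@@H](OC(=O)c3ccc(OC)cc3)C1 | intermediate
20 | 2β-alcohol: 4β-OH, 6α-anisoate, 8-methyl, C9=C10 | CC1C=C[C@@]2(C)[C@H](O)C[C@@](O)(C(C)C)[C@@H]2[C@@H](OC(=O)c3ccc(OC)cc3)C1 | intermediate
21 | allylic hydroperoxide: C10–OOH (either configuration), C8=C9, 2β-OH | CC1=CC(OO)[C@@]2(C)[C@H](O)C[C@@](O)(C(C)C)[C@@H]2[C@@H](OC(=O)c3ccc(OC)cc3)C1 | intermediate (not isolated)
22 | enone: C8=C9–C10=O, 2β-OAc, 4β-OH, 6α-anisoate | CC1=CC(=O)[C@@]2(C)[C@H](OC(C)=O)C[C@@](O)(C(C)C)[C@@H]2[C@@H](OC(=O)c3ccc(OC)cc3)C1 | intermediate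
23 | 10β-allylic alcohol: C8=C9, 2β-OAc, 4β-OH, 6α-anisoate | CC1=C[C@H](O)[C@@]2(C)[C@H](OC(C)=O)C[C@@](O)(C(C)C)[C@@H]2[C@@H](OC(=O)c3ccc(OC)cc3)C1 | intermediate
24 | 2β-acetoxy-8α,9α-epoxy-4β,10β-dihydroxy-6α-(4-methoxybenzoyloxy)-5α-daucane (CNP0371526.1) | COc1ccc(C(=O)O[C@H]2C[C@@]3(C)O[C@H]3[C@H](O)[C@]3(C)[C@@H]2[C@](O)(C(C)C)C[C@H]3OC(C)=O)cc1 | target

## Step count and least certain steps

Total: 18 steps. Longest linear sequence: 17 steps (steps 1–4 and 6–18, from 1); step 5 is a one-step side branch.

**Step 6 (key step).** The most likely failure is that the sigmatropic shift is slow, because the C1 methyl must turn inward at a fully substituted terminus. At the temperature then needed the alkoxy- and ester-substituted cyclopropane can open heterolytically and reclose to a cyclopentene (bond C6–C10). Reagent 8 can also be lost by cyclisation to a pyrazole before the hindered alkene captures it.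
Fallback, from 6 back to 10: keep the bond set but change the carbenoid to its 3-silyloxy analogue. Methyl 3-(tert-butyldimethylsilyloxy)-2-diazobut-3-enoate F1 (from methyl 2-diazo-3-oxobutanoate, TBSOTf, Et3N) is bench-stable. Its C10 is a silyl enol ether terminus, so bond formation to the electrophilic C1 is more strongly polarised. With the matched enantiomer of Rh2(PTAD)4 it should give the C9 silyl enol ether cycloadduct F2. CsF and PhNTf2 convert this into the C9 enol triflate F3, and Pd(OAc)2, PPh3, HCO2H, Bu3N reduce the triflate to C9–H, which is 10.

**Step 7.** The branched reagent may act as a hydride donor or as a base at the hindered, deactivated carbonyl. The result would be reduction, or enolisation toward C3 with loss of the C2 silyloxy group, or attack on the ester.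
Fallback, from 10 back to 11: add the smaller sp2 reagent isopropenylmagnesium bromide with CeCl3 to give the isopropenyl carbinol F4. Then hydrogenate the 1,1-disubstituted alkene with H2 and RhCl(PPh3)3, which leaves the trisubstituted ester alkene and the tetrasubstituted enol ether.

**Step 8.** Ionisation of the tertiary allylic hydroxyl with loss of water would lead to the transposed enone. Protonation of C5 from the β face would give the cis-fused ketone.
Fallback, from 11 back to 12: avoid protic acid altogether. NBS with NaHCO3 in THF–H2O attacks the enol ether and gives the 5-bromo-6-ketone F5. Bu3SnH with AIBN (or Zn, NH4Cl) then replaces bromine by hydrogen. Any cis-fused material can be equilibrated through the enol.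

**Step 16.** The ene reaction may be slow. A cis-disubstituted ring alkene is a poor acceptor, oxygen must enter next to the quaternary C1, and the single allylic hydrogen must stand perpendicular to the alkene plane, so one C8 epimer may lag.
Fallback, from 20 back to 22: an ionic 1,3-transposition. mCPBA gives the 9,10-epoxide F6 (drawn α). (PhSe)2 with NaBH4 in EtOH opens it at the less hindered C9 to the hydroxy selenide F7. H2O2 with pyridine gives, by selenoxide syn-elimination toward C8, the 10-allylic alcohol F8; this needs the C8 hydrogen cis to selenium. MnO2 oxidises only the allylic hydroxyl to the enone 2-ol F9, and Ac2O, pyridine, DMAP give 22.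

**Step 18.** Facial selectivity may be poor if the 10β-hydroxyl guides the oxidant to the β face. The epoxy alcohol can also rearrange by epoxide migration if base is present.
Fallback, from 23 back to 24: remove the directing hydroxyl. TESCl and imidazole give the triethylsilyl ether F10, whose β face is then blocked by both the silyl ether and the C1 methyl. mCPBA with NaHCO3 gives the epoxide silyl ether F11, and HF·pyridine gives 24.

## Further compounds

F1 | step 6 | methyl 3-(tert-butyldimethylsilyloxy)-2-diazobut-3-enoate | C=C(O[Si](C)(C)C(C)(C)C)C(=[N+]=[N-])C(=O)OC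
F2 | step 6 | C9 silyl enol ether analogue of 10 (9-OTBS on C8=C9) | COC(=O)C1=C(O[Si](C)(C)C(C)(C)C)C[C@@]2(C)[C@H](O[Si](C)(C)C(C)(C)C)CC(=O)C2=C(OCC)C1
F3 | step 6 | C9 enol triflate analogue of 10 | COC(=O)C1=C(OS(=O)(=O)C(F)(F)F)C[C@@]2(C)[C@H](O[Si](C)(C)C(C)(C)C)CC(=O)C2=C(OCC)C1
F4 | step 7 | isopropenyl carbinol (4β-OH, 4α-isopropenyl analogue of 11) | COC(=O)C1=CC[C@@]2(C)[C@H](O[Si](C)(C)C(C)(C)C)C[C@@](O)(C(C)=C)C2=C(OCC)C1
F5 | step 8 | 5-bromo-6-ketone (4β-OH, C5 configuration open) | COC(=O)C1=CC[C@@]2(C)[C@H](O[Si](C)(C)C(C)(C)C)C[C@@](O)(C(C)C)C2(Br)C(=O)C1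
F6 | step 16 | 9α,10α-epoxide of 20 (C8 epimers) | CC1[C@H]2O[C@H]2[C@@]3(C)[C@H](O)C[C@@](O)(C(C)C)[C@@H]3[C@@H](OC(=O)c4ccc(OC)cc4)C1
F7 | step 16 | 9β-phenylseleno-10α-ol | CC1[C@H]([Se]c2ccccc2)[C@@H](O)[C@@]3(C)[C@H](O)C[C@@](O)(C(C)C)[C@@H]3[C@@H](OC(=O)c4ccc(OC)cc4)C1
F8 | step 16 | 10α-allylic alcohol (C8=C9, 2β-OH) | CC1=C[C@@H](O)[C@@]3(C)[C@H](O)C[C@@](O)(C(C)C)[C@@H]3[C@@H](OC(=O)c4ccc(OC)cc4)C1
F9 | step 16 | enone with free 2β-OH | CC1=CC(=O)[C@@]3(C)[C@H](O)C[C@@](O)(C(C)C)[C@@H]3[C@@H](OC(=O)c4ccc(OC)cc4)C1
F10 | step 18 | 10β-triethylsilyl ether of 23 | CC1=C[C@H](O[Si](CC)(CC)CC)[C@@]2(C)[C@H](OC(C)=O)C[C@@](O)(C(C)C)[C@@H]2[C@@H](OC(=O)c3ccc(OC)cc3)C1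
F11 | step 18 | 10β-triethylsilyl ether of 24 | COc1ccc(C(=O)O[C@H]2C[C@@]3(C)O[C@H]3[C@H](O[Si](CC)(CC)CC)[C@]3(C)[C@@H]2[C@](O)(C(C)C)C[C@H]3OC(C)=O)cc1
A1 | alternative 1 | 2-diazo-5-(2-methoxy-4-methylphenyl)-6-methyl-5-(triethylsilyloxy)heptan-3-one | CC(=[N+]=[N-])C(=O)C[C@@](O[Si](CC)(CC)CC)(C(C)C)c1ccc(C)cc1OC
A2 | alternative 1 | 8a-methylazulenone (C2 ketone, C4 silyl ether with isopropyl, C6 methyl enol ether, C8 methyl, cycloheptatriene) | C[C@@]12C=CC(C)=CC(OC)=C1[C@](O[Si](CC)(CC)CC)(C(C)C)CC2=O
A3 | alternative 2 | cycloheptenone diazoketone (diazoacetyl and methyl on C1, silylated carbinol side chain on C5) | O=C1C=C(C)CC[C@@](C)(C(=O)C=[N+]=[N-])[C@@H]1[C@H](O[Si](CC)(CC)CC)C(C)C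
A4 | alternative 2 | trans-fused hydroazulene diketone (C2 ketone, C4 silyl ether with isopropyl, C6 enone with C7=C8) | O=C1C=C(C)CC[C@]2(C)[C@@H]1[C@](O[Si](CC)(CC)CC)(C(C)C)CC2=O
A5 | alternative 3 | epoxycyclopentyl dienone (C1–C2 epoxide, C4 silyl ether, dienone with 4-methoxybenzyloxy terminus) | O=C(C=C(C)C=COCc1ccc(OC)cc1)[C@H]2[C@](O[Si](CC)(CC)CC)(C(C)C)C[C@H]3O[C@@]23C
A6 | alternative 3 | trans-fused daucenone (C6 ketone, C8=C9, C10 4-methoxybenzyl ether, C2 hydroxyl, C4 silyl ether) | O=C1CC(C)=C[C@H](OCc3ccc(OC)cc3)[C@]2(C)[C@@H]1[C@](O[Si](CC)(CC)CC)(C(C)C)C[C@H]2O
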